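**Strategy.** Decalin numbering: ring A = C1–C5, C10; ring B = C5–C10; C5 is the methyl-bearing ring-fusion carbon. The route rests on forming C5–C6 by an anionic oxy-Cope rearrangement of a 2-vinylbicyclo[2.2.2]oct-5-en-2-ol. This closes ring B, sets quaternary C5 and, after loss of a bridgehead methoxide, gives the C8 ketone as a C9=C10 enone with C3 as an enol ether. The bicycle arises by Birch dearomatisation of 2,5-dimethoxytoluene (its ring becomes ring A) and an asymmetric Diels–Alder reaction. The step exploits the C8–C7–C6–C5–C4–C3 array of the target: C8 (later CH–CH3) as latent ketone, C3 (later isopropylidene carbon) as latent enol ether.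

Key step: step 6

Remark (descriptors): α is the face of the C5 methyl group, β the opposite face; (S,S)-t-Bu-box is 2,2'-(propane-2,2-diyl)bis[(4S)-4-tert-butyl-4,5-dihydro-1,3-oxazole].
Remark (assumption): compounds 1, 4, 12, 17, 23 and the bis(oxazoline) ligand are taken as purchasable.

**Step 1**
Reactants: 1 2,5-dimethoxytoluene
Product: 3 1,4-dimethoxy-2-methylcyclohexa-1,3-diene, via 1,4-dimethoxy-2-methylcyclohexa-1,4-diene 2 (not isolated)
Conditions: Li, NH3 (l), t-BuOH, THF, −78 °C; NH4Cl; then KOt-Bu (cat.), DMSO, 25 °C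
Reagents that add atoms: none
Why: Birch reduction protonates the two unsubstituted, para-related ring carbons, and base-mediated isomerisation should then move one double bond into conjugation to give the more substituted 1,4-dialkoxy-1,3-diene (dearomatisation, no stereocentre).

**Step 2**
Reactants: 3 1,4-dimethoxy-2-methylcyclohexa-1,3-diene; 4 3-[(E)-but-2-enoyl]-1,3-oxazolidin-2-one
Product: 5 3-{[(1R,2S,3S,4R)-1,4-dimethoxy-3,5-dimethylbicyclo[2.2.2]oct-5-en-2-yl]carbonyl}-1,3-oxazolidin-2-one (acyl group syn, 3-methyl anti to the C5=C6 bridge)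
Conditions: [Cu((S,S)-t-Bu-box)](SbF6)2 (10 mol %), CH2Cl2, −20 to 0 °C
Reagents that add atoms: none
Why: In this catalytic enantioselective Diels–Alder reaction the chelated s-cis imide should be attacked on its Cα-Re face in an endo transition state, and the methyl group of the diene directs the "para" orientation (acyl carbon to the terminus remote from the methyl-bearing carbon), so both bridgeheads and the two new CH centres are set together.

**Step 3**
Reactants: 5 the Diels–Alder imide
Product: 6 (1R,2S,3S,4R)-1,4-dimethoxy-3,5-dimethylbicyclo[2.2.2]oct-5-ene-2-carboxylic acid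
Conditions: LiOH, H2O2, THF/H2O, 0 °C; Na2SO3; HCl
Reagents that add atoms: hydrogen peroxide, OO
Why: Lithium hydroperoxide should cleave the exocyclic imide carbonyl selectively (imide hydrolysis) and sulfite reduces the peracid, with no stereocentre touched.

**Step 4**
Reactants: 6 the bicyclic acid
Product: 8 (1R,3R,4R)-1,4-dimethoxy-3,5-dimethylbicyclo[2.2.2]oct-5-en-2-one (3-methyl anti to the C5=C6 bridge), via 2-hydroperoxy acid 7 (not isolated)
Conditions: LiN(i-Pr)2 (2.2 equiv), THF, 0 °C; O2, −78 °C; then 2 M HCl, 25 °C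
Reagents that add atoms: dioxygen, O=O
Why: In this oxidative decarboxylation the acid dianion is oxygenated at the α-carbon and the α-hydroperoxy acid should fragment to the ketone with loss of CO2 and water, which removes the former acyl-bearing stereocentre and leaves the others intact.

**Step 5**
Reactants: 8 the bicyclic ketone
Product: 9 (1R,2R,3S,4R)-2-ethenyl-1,4-dimethoxy-3,5-dimethylbicyclo[2.2.2]oct-5-en-2-ol (vinyl syn to the C5=C6 bridge)
Conditions: CH2=CHMgBr, CeCl3, THF, −78 °C
Reagents that add atoms: vinylmagnesium bromide, C=C[Mg]Br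
Why: Cerium-mediated Grignard 1,2-addition should occur from the face of the alkene bridge, which is less hindered than the ethano face that also carries the neighbouring methyl group, so the vinyl group ends syn to the alkene as the sigmatropic step requires, while CeCl3 suppresses enolisation.

**Step 6**
Reactants: 9 the vinyl carbinol
Product: 11 (4aS)-6-methoxy-1,4a-dimethyl-4,4a,7,8-tetrahydronaphthalen-2(3H)-one, via cis-fused β-methoxy ketone 10 (not isolated)
Conditions: KH, 18-crown-6, THF, 0 to 25 °C; then MeOH, 25 °C; aq. NH4Cl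
Reagents that add atoms: none
Why: This is an anionic oxy-Cope rearrangement, a [3,3]-sigmatropic shift of a 1,5-dien-3-olate whose closest precedent is the conversion of 2-vinylbicyclo[2.2.2]oct-5-en-2-olates into octalones: the crown-ether-separated potassium alkoxide breaks the C8–C3 bond and joins the vinyl terminus C6 to the methyl-bearing alkene carbon C5 through the boat transition state enforced by the bicycle. Ring B (C5–C10) is closed by this single suprafacial six-centre bond formation, while the former cyclohexadiene ring becomes ring A. The new quaternary stereocentre C5 is controlled by the bicyclic framework, because C6 can reach C5 only on the face on which C8 sits, so the absolute configuration fixed in step 2 is transferred to C5. The step needs the vinyl group syn to the alkene bridge, which step 5 secures. The bridgehead methoxy group at C10 becomes β to the new C8 carbonyl only after the rearrangement, so proton exchange in methanol and E1cB loss of methoxide should give the C9=C10 enone and leave C3 as its methyl enol ether. The C9 and C10 stereocentres are erased on purpose and reset in step 8.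

**Step 7**
Reactants: 12 2,6-dimethylanisole
Product: 13 1-(bromomethyl)-2-methoxy-3-methylbenzene
Conditions: NBS, AIBN (cat.), PhCF3, 80 °C
Reagents that add atoms: N-bromosuccinimide, O=C1CCC(=O)N1Br
Why: Wohl–Ziegler radical bromination should functionalise one of the two equivalent benzylic methyl groups (no stereocentre).

**Step 8**
Reactants: 11 the enone; 13 the benzyl bromide
Product: 15 (1R,4aR,8aS)-6-methoxy-1-[(2-methoxy-3-methylphenyl)methyl]-1,4a-dimethyl-3,4,4a,7,8,8a-hexahydronaphthalen-2(1H)-one (trans-fused; arylmethyl β, both methyl groups α), via trans-fused lithium enolate 14 (not isolated)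
Conditions: Li, NH3 (l), THF, t-BuOH (1 equiv), −78 °C; isoprene; then 13, THF, −78 to −33 °C; NH4Cl
Reagents that add atoms: none
Why: Dissolving-metal reductive alkylation of the enone should protonate C10 axially to give the trans ring fusion and deliver the C8–C9 enolate regiospecifically, which is benzylated on the β face opposite to the axial C5 methyl group.

**Step 9**
Reactants: 15 the benzylated ketone
Product: 16 (1R,4aR,8aS)-6-methoxy-1-[(2-methoxy-3-methylphenyl)methyl]-1,4a-dimethyl-2-methylidene-1,2,3,4,4a,7,8,8a-octahydronaphthalene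
Conditions: Ph3PCH3Br, KOt-Bu, toluene, 90 °C
Reagents that add atoms: methyltriphenylphosphonium bromide, C[P+](c1ccccc1)(c1ccccc1)c1ccccc1.[Br-]
Why: Wittig methylenation with excess non-stabilised ylide should convert the hindered C8 ketone, to which the enol ether and aryl ether are inert.

**Step 10**
Reactants: 16 the methylidene enol ether; 17 acrolein
Product: 18 hetero-Diels–Alder adduct: 2H-pyran cis-fused at C3–C4 of ring A on the β face (C3 carries OMe and the ring oxygen, C4 the ring CH2), rest of the skeleton as in 16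
Conditions: Yb(fod)3 (5 mol %), hydroquinone (cat.), CH2Cl2, 40 °C (sealed)
Reagents that add atoms: none
Why: The inverse-electron-demand hetero-Diels–Alder reaction of acrolein as 1-oxadiene with the electron-rich enol ether should form the C4–C bond regiospecifically at the enol ether β-carbon from the face opposite to the C5 methyl group (the C4 configuration is corrected in step 11).

**Step 11**
Reactants: 18 the cyclic mixed ketal
Product: 21 3-[(1S,4aS,5R,8aR)-5-[(2-methoxy-3-methylphenyl)methyl]-5,8a-dimethyl-6-methylidene-2-oxodecahydronaphthalen-1-yl]propanoic acid (side chain α, equatorial), via 4-epi keto aldehyde 19 (not isolated), via 4-epi keto acid 20 (not isolated)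
Conditions: oxalic acid, THF/H2O, 25 °C; NaClO2, NaH2PO4, 2-methylbut-2-ene, t-BuOH/H2O, 0 °C; then NaOH, MeOH/H2O, 25 °C; HCl
Reagents that add atoms: water, O; sodium chlorite, [Na+].[O-]Cl=O
Why: Mild acid hydrolysis of the mixed ketal should free the C3 ketone and the aldehyde, Pinnick oxidation gives the acid chemoselectively, and base equilibration through the C3 enolate places the C4 side chain in the more stable equatorial position, cis to the C5 methyl group.

**Step 12**
Reactants: 21 the keto acid
Product: 22 3-[(1S,4aR,5S,6R,8aR)-5-[(2-methoxy-3-methylphenyl)methyl]-5,6,8a-trimethyl-2-oxodecahydronaphthalen-1-yl]propanoic acid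
Conditions: H2 (1 atm), palladium on carbon (Pd/C), EtOAc, 25 °C
Reagents that add atoms: none
Why: Heterogeneous catalytic hydrogenation should add hydrogen to the exocyclic methylene from the β face, away from the axial α methyl groups at C5 and C9, to give the equatorial α methyl group at C8.

**Step 13**
Reactants: 22 the saturated keto acid; 23 S-phenyl 2-methylpropanethioate
Product: 25 3-[(1S,4aR,5S,6R,8aR)-5-[(2-methoxy-3-methylphenyl)methyl]-5,6,8a-trimethyl-2-(propan-2-ylidene)decahydronaphthalen-1-yl]propanoic acid, via spiro β-lactone 24 (not isolated)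
Conditions: LiN(i-Pr)2, 23 (2.5 equiv), THF, −78 to 0 °C; aq. HCl (pH 4); then SiO2, toluene, 110 °C
Reagents that add atoms: none
Why: In this β-lactone olefination, aldol addition of the thioester enolate to the C3 ketone and lactonisation with loss of thiophenolate give the spiro β-lactone, whose thermal [2+2] cycloreversion should expel CO2 and give the tetrasubstituted alkene without cationic intermediates, so neither double-bond migration nor loss of the C4 configuration is expected.

**Step 14**
Reactants: 25 the aryl methyl ether acid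
Product: 26 3-[(1S,4aR,5S,6R,8aR)-5-[(2-hydroxy-3-methylphenyl)methyl]-5,6,8a-trimethyl-2-(propan-2-ylidene)decahydronaphthalen-1-yl]propanoic acid
Conditions: NaSEt, DMF, 130 °C; then aq. HCl
Reagents that add atoms: none
Why: SN2 demethylation of the aryl methyl ether by ethanethiolate should proceed with the acid present as its carboxylate and without touching the alkene or the stereocentres.

**Step 15**
Reactants: 26 the phenol acid
Product: 27 3-[(1S,4aR,5S,6R,8aR)-5,6,8a-trimethyl-5-[(5-methyl-3,6-dioxocyclohexa-1,4-dien-1-yl)methyl]-2-(propan-2-ylidene)decahydronaphthalen-1-yl]propanoic acid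
Conditions: K2[ON(SO3)2], KH2PO4, acetone/H2O, 25 °C
Reagents that add atoms: potassium nitrosodisulfonate, [K+].[K+].[O]N(S(=O)(=O)[O-])S(=O)(=O)[O-]
Why: Teuber oxidation of the 2,6-dialkylphenol with a free para position should give the 2,6-disubstituted 1,4-benzoquinone.

**Compound list**

1 | 2,5-dimethoxytoluene | COc1ccc(OC)c(C)c1 | starting material
2 | 1,4-dimethoxy-2-methylcyclohexa-1,4-diene (not isolated) | COC1=C(C)CC(OC)=CC1 | intermediate
3 | 1,4-dimethoxy-2-methylcyclohexa-1,3-diene | COC1=CC(C)=C(OC)CC1 | intermediate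
4 | 3-[(E)-but-2-enoyl]-1,3-oxazolidin-2-one | C/C=C/C(=O)N1CCOC1=O | starting material
5 | 3-{[(1R,2S,3S,4R)-1,4-dimethoxy-3,5-dimethylbicyclo[2.2.2]oct-5-en-2-yl]carbonyl}-1,3-oxazolidin-2-one | CO[C@]12CC[C@](OC)(C(C)=C1)[C@@H](C)[C@@H]2C(=O)N3CCOC3=O | intermediate
6 | (1R,2S,3S,4R)-1,4-dimethoxy-3,5-dimethylbicyclo[2.2.2]oct-5-ene-2-carboxylic acid | CO[C@]12CC[C@](OC)(C(C)=C1)[C@@H](C)[C@@H]2C(=O)O | intermediate
7 | 2-hydroperoxy-1,4-dimethoxy-3,5-dimethylbicyclo[2.2.2]oct-5-ene-2-carboxylic acid (C2 undefined; not isolated) | CO[C@]12CC[C@](OC)(C(C)=C1)[C@@H](C)C2(OO)C(=O)O | intermediate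
8 | (1R,3R,4R)-1,4-dimethoxy-3,5-dimethylbicyclo[2.2.2]oct-5-en-2-one | CO[C@]12CC[C@](OC)(C(C)=C1)[C@@H](C)C2=O | intermediate
9 | (1R,2R,3S,4R)-2-ethenyl-1,4-dimethoxy-3,5-dimethylbicyclo[2.2.2]oct-5-en-2-ol | CO[C@]12CC[C@](OC)(C(C)=C1)[C@@H](C)[C@]2(O)C=C | intermediate
10 | cis-fused 6,8a-dimethoxy-1,4a-dimethyl-3,4,4a,7,8,8a-hexahydronaphthalen-2(1H)-one (not isolated) | COC1=C[C@]2(C)CCC(=O)[C@H](C)[C@]2(OC)CC1 | intermediate
11 | (4aS)-6-methoxy-1,4a-dimethyl-4,4a,7,8-tetrahydronaphthalen-2(3H)-one | COC1=C[C@]2(C)CCC(=O)C(C)=C2CC1 | intermediate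
12 | 2,6-dimethylanisole | COc1c(C)cccc1C | starting material
13 | 1-(bromomethyl)-2-methoxy-3-methylbenzene | COc1c(C)cccc1CBr | intermediate
14 | lithium (4aR,8aS)-6-methoxy-1,4a-dimethyl-3,4,4a,7,8,8a-hexahydronaphthalen-2-olate (not isolated) | [Li+].COC1=C[C@]2(C)CCC([O-])=C(C)[C@H]2CC1 | intermediate
15 | (1R,4aR,8aS)-6-methoxy-1-[(2-methoxy-3-methylphenyl)methyl]-1,4a-dimethyl-3,4,4a,7,8,8a-hexahydronaphthalen-2(1H)-one | Cc1cccc(C[C@]2(C)[C@H]3CCC(OC)=C[C@]3(C)CCC2=O)c1OC | intermediate
16 | (1R,4aR,8aS)-6-methoxy-1-[(2-methoxy-3-methylphenyl)methyl]-1,4a-dimethyl-2-methylidene-1,2,3,4,4a,7,8,8a-octahydronaphthalene | Cc1cccc(C[C@]2(C)[C@H]3CCC(OC)=C[C@]3(C)CCC2=C)c1OC | intermediate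
17 | acrolein | C=CC=O | starting material
18 | hetero-Diels–Alder adduct of 16 with acrolein (2H-pyran cis-fused at C3–C4, β face; C3–OMe) | Cc1cccc(C[C@]2(C)[C@H]3CC[C@]4(OC)OC=CC[C@@H]4[C@]3(C)CCC2=C)c1OC | intermediate
19 | 3-[(1R,4aS,5R,8aR)-5-[(2-methoxy-3-methylphenyl)methyl]-5,8a-dimethyl-6-methylidene-2-oxodecahydronaphthalen-1-yl]propanal (4-epi; not isolated) | Cc1cccc(C[C@]2(C)[C@H]3CCC(=O)[C@H](CCC=O)[C@]3(C)CCC2=C)c1OC | intermediate
20 | 3-[(1R,4aS,5R,8aR)-5-[(2-methoxy-3-methylphenyl)methyl]-5,8a-dimethyl-6-methylidene-2-oxodecahydronaphthalen-1-yl]propanoic acid (4-epi; not isolated) | Cc1cccc(C[C@]2(C)[C@H]3CCC(=O)[C@H](CCC(=O)O)[C@]3(C)CCC2=C)c1OC | intermediate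
21 | 3-[(1S,4aS,5R,8aR)-5-[(2-methoxy-3-methylphenyl)methyl]-5,8a-dimethyl-6-methylidene-2-oxodecahydronaphthalen-1-yl]propanoic acid | Cc1cccc(C[C@]2(C)[C@H]3CCC(=O)[C@@H](CCC(=O)O)[C@]3(C)CCC2=C)c1OC | intermediate
22 | 3-[(1S,4aR,5S,6R,8aR)-5-[(2-methoxy-3-methylphenyl)methyl]-5,6,8a-trimethyl-2-oxodecahydronaphthalen-1-yl]propanoic acid | Cc1cccc(C[C@]2(C)[C@H]3CCC(=O)[C@@H](CCC(=O)O)[C@]3(C)CC[C@H]2C)c1OC | intermediate
23 | S-phenyl 2-methylpropanethioate | CC(C)C(=O)Sc1ccccc1 | starting material
24 | spiro β-lactone at C3 (3',3'-dimethyl-4'-oxo-oxetane spiro-fused to ring A; spiro centre undefined; not isolated) | Cc1cccc(C[C@]2(C)[C@H]3CCC4(OC(=O)C4(C)C)[C@@H](CCC(=O)O)[C@]3(C)CC[C@H]2C)c1OC | intermediate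
25 | 3-[(1S,4aR,5S,6R,8aR)-5-[(2-methoxy-3-methylphenyl)methyl]-5,6,8a-trimethyl-2-(propan-2-ylidene)decahydronaphthalen-1-yl]propanoic acid | Cc1cccc(C[C@]2(C)[C@H]3CCC(=C(C)C)[C@@H](CCC(=O)O)[C@]3(C)CC[C@H]2C)c1OC | intermediate
26 | 3-[(1S,4aR,5S,6R,8aR)-5-[(2-hydroxy-3-methylphenyl)methyl]-5,6,8a-trimethyl-2-(propan-2-ylidene)decahydronaphthalen-1-yl]propanoic acid | Cc1cccc(C[C@]2(C)[C@H]3CCC(=C(C)C)[C@@H](CCC(=O)O)[C@]3(C)CC[C@H]2C)c1O | intermediate
27 | 3-[(1S,4aR,5S,6R,8aR)-5,6,8a-trimethyl-5-[(5-methyl-3,6-dioxocyclohexa-1,4-dien-1-yl)methyl]-2-(propan-2-ylidene)decahydronaphthalen-1-yl]propanoic acid | CC1=CC(=O)C=C(C[C@]2(C)[C@H]3CCC(=C(C)C)[C@@H](CCC(=O)O)[C@]3(C)CC[C@H]2C)C1=O | target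

**Step count.** Total: 15 steps. Longest linear sequence: 14 steps (steps 1–6 and 8–15; step 7 is the side branch).

**Steps most likely to fail**

Step 2. Facial and endo control may erode if the electron-rich diene reacts through a stepwise Michael-type pathway, and the diene may lose methanol and aromatise under the cationic copper Lewis acid. The fallback sets out from 3 and replaces catalyst control by auxiliary control. Cycloaddition with (R)-4-benzyl-3-[(E)-but-2-enoyl]-1,3-oxazolidin-2-one promoted by Me2AlCl in CH2Cl2 at −78 °C should give the auxiliary-bearing endo adduct F1, since the diene adds to the face of the chelated s-cis imide opposite to the benzyl group. Cleavage with LiOH/H2O2 comes back to the route at acid 6.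

Step 10. The cycloaddition may be too slow at the hindered C4 next to quaternary C5, so that acrolein polymerises or the enol ether hydrolyses first. The fallback sets out from 16 and uses a far more electrophilic oxadiene, 2,2-dimethyl-5-methylidene-1,3-dioxane-4,6-dione, generated in the flask from 2,2-dimethyl-1,3-dioxane-4,6-dione and formaldehyde (ethylenediammonium diacetate cat., MeCN, 25 °C). This should give the pyrano-dioxinone hetero-Diels–Alder adduct F2. Hot pyridine/water (ring opening and decarboxylation), dilute HCl (ketal hydrolysis) and NaOH (C4 equilibration) then rejoin the route at keto acid 21.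

Step 13. The thioester enolate may enolise the hindered α-branched C3 ketone, or the aldolate may revert, instead of closing the β-lactone. The fallback sets out from 22. Esterification with Me3SiCHN2 in MeOH/toluene gives the keto methyl ester F3. A mixed McMurry coupling with excess acetone (TiCl4, Zn, pyridine, THF, reflux) should give the isopropylidene methyl ester F4. NaSEt in DMF at 130 °C then cleaves both the aryl methyl ether and the methyl ester and returns to the route at phenol acid 26.

**Further compounds**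

F1 | step 2 | (R)-4-benzyl-3-{[(1R,2S,3S,4R)-1,4-dimethoxy-3,5-dimethylbicyclo[2.2.2]oct-5-en-2-yl]carbonyl}-1,3-oxazolidin-2-one | CO[C@]12CC[C@](OC)(C(C)=C1)[C@@H](C)[C@@H]2C(=O)N3[C@H](Cc4ccccc4)COC3=O
F2 | step 10 | hetero-Diels–Alder adduct of 16 with 2,2-dimethyl-5-methylidene-1,3-dioxane-4,6-dione (pyrano[2,3-d][1,3]dioxin-4-one fused at C3–C4; C3–OMe) | Cc1cccc(C[C@]2(C)[C@H]3CCC4(OC)OC5=C(CC4[C@]3(C)CCC2=C)C(=O)OC(C)(C)O5)c1OC
F3 | step 13 | methyl 3-[(1S,4aR,5S,6R,8aR)-5-[(2-methoxy-3-methylphenyl)methyl]-5,6,8a-trimethyl-2-oxodecahydronaphthalen-1-yl]propanoate | Cc1cccc(C[C@]2(C)[C@H]3CCC(=O)[C@@H](CCC(=O)OC)[C@]3(C)CC[C@H]2C)c1OC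
F4 | step 13 | methyl 3-[(1S,4aR,5S,6R,8aR)-5-[(2-methoxy-3-methylphenyl)methyl]-5,6,8a-trimethyl-2-(propan-2-ylidene)decahydronaphthalen-1-yl]propanoate | Cc1cccc(C[C@]2(C)[C@H]3CCC(=C(C)C)[C@@H](CCC(=O)OC)[C@]3(C)CC[C@H]2C)c1OC
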